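The data come from a simulation with constants of no real substance, and the scatter is random.

The pitfall in these runs is to take the product excess for the catalyst's preference.

the same everywhere: left-handed substrate 0.10 M; right-handed substrate 0.10 M
- grey: reagent 0.40 equiv (fed, over 40 min); free catalyst 2.5 mol%; run made earlier; the fed solution adds 0.50 times the starting volume
- amber: reagent 1.6 equiv (fed, over 40 min); free catalyst 2.5 mol%; run made earlier; the fed solution adds 0.50 times the starting volume
- green: reagent 0.80 equiv (fed, over 40 min); free catalyst 1.2 mol%; run made earlier; the fed solution adds 0.50 times the starting volume
- flask: reagent 0.800 equiv (fed, over 40 min); free catalyst 2.5 mol%; the fed solution adds 0.50 times the starting volume; time 2.0 h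

- grey (time / min: left-handed product / %, right-handed product / %, left-handed substrate / %): 15.0: 2.3, 2.6, 49.5; 40.0: 6.0, 6.3, 47.8; 80.0: 8.2, 8.5, 46.3; 120: 10.5, 8.4, 47.5
- amber (time / min: left-handed product / %, right-handed product / %, left-handed substrate / %): 15.0: 6.8, 10.9, 47.2; 40.0: 22.3, 24.2, 42.1; 80.0: 26.0, 24.7, 37.3; 120: 25.9, 27.0, 38.4
- green (time / min: left-handed product / %, right-handed product / %, left-handed substrate / %): 10.0: 1.0, 1.6, 51.3; 20.0: 3.7, 6.4, 48.2; 50.0: 10.6, 10.8, 46.5; 120: 16.4, 12.8, 44.8

(each reading ± 1 percentage point)

- free catalyst is single-handed; left-handed substrate and right-handed substrate are mirror images of each other, charged as a racemate, each of them at the stated concentration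
- amounts are per litre of the starting volume; all of the dose is in the solution fed
- the numbers in the tables scatter by 1 percentage point (one standard deviation)
- on the list of suspects stand: free catalyst + left-handed substrate <-> catalyst intermediate A; free catalyst + right-handed substrate <-> catalyst intermediate B; reagent + catalyst intermediate A -> free catalyst + left-handed product; reagent + catalyst intermediate B -> free catalyst + right-handed product; free catalyst <-> dormant form; free catalyst -> spent catalyst; left-handed product <-> right-handed product
- an excess is the difference of the two amounts in percent of their sum
- an excess is below zero if the other one leads

- excess of left-handed product over right-handed product in the product at 12 min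
- excess of left-handed product over right-handed product in the product at 2.0 h
- part of the left-handed substrate and right-handed substrate charged together that has reacted at 2.0 h

How strongly does the catalyst prefer one substrate? The list of suspects holds no step between the substrates, so their losses keep the preference on record. If each substrate falls in proportion to its own concentration, integrating both rates gives the selectivity factor s, the logarithm of c(right-handed substrate) over its start divided by the same logarithm for c(left-handed substrate). The green run at 120 min, with right-handed substrate reckoned as the rest of the charge, gives s = 5.95. Fresh product should therefore carry an excess of −71.2%.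

Yet the green run at 20.0 min shows −26.7%. How long does an excess last? Take steady production and an excess that decays first-order with a memory time τ. Integration then gives excess = fresh excess × (τ/t) × (1 − exp(−t/τ)). The green run has the flask's reagent charge, and setting the bracket to one gives the memory time τ as 7.50 min, a rough reading given the scatter.

For the flask at 12 min, this rule gives −35.6%. Does anything survive to 2.0 h? The end of the feed lies 10.7 memory times earlier, and hardly any of the excess standing then remains, so this reckoning puts the final excess near zero.

The forecast gives −25%, −1% and 34%, holding that “the products interconvert with a half-life of a few minutes, independent of the feed”. Its early value is less negative than the reckoning here.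

The flask gives −37.5%, −0.111% and 34.6%.

    free catalyst + left-handed substrate ⇌ catalyst intermediate A (K = 5.10 M⁻¹, k = 19.0 M⁻¹ s⁻¹)
    free catalyst + right-handed substrate ⇌ catalyst intermediate B (K = 140 M⁻¹, k = 7.40 M⁻¹ s⁻¹)
    reagent + catalyst intermediate A → free catalyst + left-handed product (k = 3.90 M⁻¹ s⁻¹)
    reagent + catalyst intermediate B → free catalyst + right-handed product (k = 1.50 M⁻¹ s⁻¹)
    free catalyst ⇌ dormant form (K = 1.30, k = 2.40 × 10⁻⁴ s⁻¹)
    free catalyst → spent catalyst (k = 0.00350 s⁻¹)
    left-handed product ⇌ right-handed product (k = 0.00150 s⁻¹)

At 2.00 h the flask's reagent still goes to right-handed product at 4.1 times the rate of left-handed product, yet the flask holds 17.3% and 17.3% of them, 80.0 min after the feed ended, which is 10.7 memory times as read from the green run. The memory-time rule contains no catalyst term, so it gives −35.6% again for the same flask with 10 mol% of free catalyst, and that flask shows −34.0%.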